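In the dawn run the isomer of the product stayed behind target, and the measure of that lag is what we carry to the new flask, which has half the catalyst.

- dawn: substrate 20 mM; gas 1 mM (held); catalyst 1 mol%; run made earlier
- flask: substrate 20 mM; gas 1.0 mM (held); catalyst 0.5 mol%; time 15 d

- dawn (time / h: isomer of the product / %, target / %): 2.00: 0.3, 0.8; 6.00: 1.7, 3.0; 10.0: 2.4, 4.6; 15.0: 3.5, 7.0; 20.0: 4.6, 9.7; 30.0: 6.5, 12.8; 40.0: 8.9, 15.3

(scatter of a reading: 0.3 percentage points)

- for target the crystals are counted in
- as a solid, counted per litre of solution: crystals
- at the start none of reagent is dissolved
- what may be going on: substrate + reagent <-> target; substrate + reagent <-> isomer of the product; target + catalyst <-> isomer of the product + catalyst; crystals <-> target; gas <-> reagent; substrate <-> dormant form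
- no earlier run changes the charge of catalyst; that part of a forecast is a guess

* ratio of isomer of the product to target at 3.0 h
* ratio of isomer of the product to target at 15 d

Target and the isomer of the product both come from substrate and reagent, each at a rate equal to its rate constant times substrate times reagent. So, while neither goes back or on, the fractions of the charge they gain stand in the ratio of those two constants, however much substrate and reagent remain. At 2.00 h the isomer reads 0.3 % with a scatter of 0.3 percentage points, so we sum the readings from 10.0 h to 20.0 h and get 0.493 as isomer gained per target gained, our reading of the selectivity factor. At 30.0 h and 40.0 h the dawn ratio reads 0.508 and 0.582, so the last reading stands above this factor. For 3.0 h in the new flask we therefore commit to the factor itself. For 15 d we commit to a ratio above it, but we give no size, because that time lies far beyond the last reading and no earlier run changes the catalyst.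

The forecast gives 0.47 and 1.1, its later figure resting on the reading that “This hints at slow catalysed isomerisation”.

    substrate + reagent ⇌ target (K = 2400 L mol⁻¹, k = 0.0131 L mol⁻¹ s⁻¹)
    substrate + reagent ⇌ isomer of the product (K = 2100 L mol⁻¹, k = 0.00592 L mol⁻¹ s⁻¹)
    target + catalyst ⇌ isomer of the product + catalyst, rate k3*[catalyst]*[target] forward; the back reaction follows from the equilibrium constant (k = 0.00512 L mol⁻¹ s⁻¹)
    crystals ⇌ target, rate k4*(cs4 - [target]) while solid is left; crystals form when [target] > cs4 (solubility = 18.0 mM, k = 0.00130 s⁻¹)
    gas ⇌ reagent, rate k5*(csat - [reagent]) (kL = 5.32 × 10⁻⁵ s⁻¹)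
    substrate ⇌ dormant form (K = 1.57, k = 1.42 × 10⁻⁵ s⁻¹)

The new flask gives 0.459 at 3.0 h and 0.863 at 15 d, which is 1.75 times the selectivity factor. In this flask the half-life of the isomer of the product for going back to substrate and reagent is 2.8 d, shorter than the 15 d allowed. The neighbouring flask with 80 mM of substrate reads 0.465 at 3.0 h, and at 15 d, holding 9.70 % of its charge as crystals, it reads 0.658, which is 1.33 times the selectivity factor.

The earlier runs and the new flask stem from a simulated flask on assumed constants; the scatter is artificial.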